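**Plan**

1. Numbering (carotenoid): acyclic end C1–C15, ring end C1'–C15', butenyl side chain on C2' = C1''–C4''. The first cut is the C10–C11 single bond. The unit C8–C9(CH3)=C10H–C11H=C12H is the retron of a syn-methylmetalation of a terminal alkyne C9≡C10 followed by alkenyl–alkenyl coupling, so the C9 methyl group, the C9=C10 geometry and the C10–C11 bond arise in one operation; no ring takes part (ring C1'–C6' is remote).
2. Left half (C1–C10, trienyne 14): cut C7=C8 and C3=C4 (two Horner–Wadsworth–Emmons reactions) back to aldehyde 7, which is hydrated and oxidised (R)-lavandulol.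
3. Right half (iodide 35): cut C11=C12 (Takai), C11'=C12' (Wittig with the C10 dialdehyde), the C15 phosphonium salt back to ring enone 30, then ring bond C1'–C6' (cationic closure of open-chain hydroxy dienone 29), the C4'' terminus (cross-metathesis), C5'=C6' (methylalumination) and C2'–C1'' (auxiliary alkylation).
4. Forward order: the left chain is grown from C2. On the right, C2' is set, the open chain is built, ring C1'–C6' is closed (the only ring-forming step), and the chain is extended to C11. The halves are joined at C10–C11 and the ester is reduced last.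
5. Stereochemistry: C2 from (R)-lavandulol; C2' from alkylation on (S)-4-benzyloxazolidin-2-one; C6' relayed from C2' through a chair-like cyclisation. The E-alkenes come from syn-carbometalation, stabilised phosphorus reagents, the Takai reaction and retention in the coupling.
6. Helpers: C4'' is carried as a methyl ester (it deactivates the side-chain alkene during ring closure and is reduced at the end). The tertiary C1 hydroxyl is a triethylsilyl ether through the aldehyde stages and an aluminium alkoxide during the union.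

Key step: step 21

Assumption: (R)-(−)-lavandulol is bought as the single enantiomer; conjugate bases made in the flask (enolates, ylides, phosphonate anions) are taken as the reacting form of their precursor and carry no number.

**Route**

Step 1
Reactants: 1 (R)-lavandulol
Product: 2 (R)-lavandulyl acetate
Conditions: Ac2O, pyridine, DMAP (cat.), CH2Cl2, 0 °C → rt
Reagents that add atoms: acetic anhydride, CC(=O)OC(C)=O
Why: Esterification blocks the primary hydroxyl so that it cannot add to a mercurinium ion in step 2; the stereocentre is not touched.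

Step 2
Reactants: 2 (R)-lavandulyl acetate
Product: 5 (2S)-2-(2-hydroxypropan-2-yl)-5-methylhex-4-en-1-ol, via organomercurial 3 (not isolated), via hydroxy acetate 4 (not isolated)
Conditions: Hg(OAc)2 (1.05 equiv), THF/H2O, 0 °C; then NaBH4, 3 M NaOH, 0 °C; then MeOH, rt
Reagents that add atoms: water, O
Why: Oxymercuration–demercuration (Markovnikov hydration): divalent mercury should attack the 1,1-disubstituted isopropenyl group much faster than the trisubstituted prenyl alkene (as in limonene to α-terpineol), NaBH4 replaces Hg by H, and the alkaline medium cleaves the acetate; no stereocentre is formed.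

Step 3
Reactants: 5 (2S)-2-(2-hydroxypropan-2-yl)-5-methylhex-4-en-1-ol
Product: 6 bis(triethylsilyl) ether of 5
Conditions: TESOTf (2.5 equiv), 2,6-lutidine, CH2Cl2, −78 → 0 °C
Reagents that add atoms: triethylsilyl triflate, CC[Si](CC)(CC)OS(=O)(=O)C(F)(F)F
Why: Silyl triflate silylation protects the hindered tertiary alcohol as well as the primary one, which is needed because a free β-hydroxy aldehyde would undergo retro-aldol cleavage later.

Step 4
Reactants: 6 bis(triethylsilyl) ether
Product: 7 (2R)-5-methyl-2-[2-(triethylsilyloxy)propan-2-yl]hex-4-enal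
Conditions: (COCl)2, DMSO, CH2Cl2, −78 → −40 °C; then Et3N, −78 °C → rt
Reagents that add atoms: none
Why: Under Swern oxidation conditions a primary triethylsilyl ether is cleaved and oxidised directly to the aldehyde while the tertiary silyl ether stays; low temperature and short amine contact should keep the α-stereocentre.

Step 5
Reactants: 7 aldehyde; 8 triethyl (E)-3-methyl-4-phosphonobut-2-enoate
Product: 9 ethyl (2E,4E,6S)-3,9-dimethyl-6-[2-(triethylsilyloxy)propan-2-yl]deca-2,4,8-trienoate
Conditions: 8, LiHMDS, THF, −78 → 0 °C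
Reagents that add atoms: none
Why: Horner–Wadsworth–Emmons olefination with the stabilised vinylogous phosphonate should form C3=C4 with E geometry and keep the E geometry at C5=C6, adding C4–C7 with the C5 methyl group in one step.

Step 6
Reactants: 9 dienoate
Product: 10 (2E,4E,6S)-3,9-dimethyl-6-[2-(triethylsilyloxy)propan-2-yl]deca-2,4,8-trien-1-ol
Conditions: DIBAL-H, CH2Cl2, −78 °C; Rochelle salt
Reagents that add atoms: none
Why: DIBAL-H reduces the conjugated ester in a 1,2 sense to the allylic alcohol and leaves the silyl ether and alkenes alone.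

Step 7
Reactants: 10 dienol
Product: 11 (2E,4E,6S)-3,9-dimethyl-6-[2-(triethylsilyloxy)propan-2-yl]deca-2,4,8-trienal
Conditions: MnO2, CH2Cl2, rt
Reagents that add atoms: none
Why: MnO2 oxidation is selective for the allylic alcohol and gives the dienal without moving the alkenes.

Step 8
Reactants: 11 dienal; 12 diethyl [3-(trimethylsilyl)prop-2-yn-1-yl]phosphonate
Product: 14 (3S,4E,6E,8E)-2,6-dimethyl-3-(3-methylbut-2-en-1-yl)undeca-4,6,8-trien-10-yn-2-ol, via silylated trienyne 13 (not isolated)
Conditions: 12, LiHMDS, THF, −78 → 0 °C; then TBAF, THF, 0 → 40 °C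
Reagents that add atoms: none
Why: Horner–Wadsworth–Emmons olefination with the propargylic phosphonate should give the (E)-enyne (C7=C8, C9≡C10), and fluoride then removes both the alkynyl SiMe3 and the O–SiEt3 group to free the terminal alkyne and the tertiary alcohol.

Step 9
Reactants: 15 hex-5-ynoic acid; 16 (S)-4-benzyloxazolidin-2-one
Product: 18 (S)-4-benzyl-3-(hex-5-ynoyl)oxazolidin-2-one, via mixed anhydride 17 (not isolated)
Conditions: PivCl, Et3N, THF, −20 °C; then 16, LiCl, −20 °C → rt
Reagents that add atoms: none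
Why: N-Acylation through the mixed pivalic anhydride attaches the auxiliary; the acid already holds C1'–C6' with the alkyne that becomes C5'=C6'.

Step 10
Reactants: 18 imide; 19 1-bromo-3-methylbut-2-ene
Product: 20 (S)-4-benzyl-3-[(2R)-2-(3-methylbut-2-en-1-yl)hex-5-ynoyl]oxazolidin-2-one
Conditions: NaHMDS, THF, −78 °C; then 19, −78 → −40 °C
Reagents that add atoms: none
Why: Evans alkylation: the chelated (Z)-sodium enolate is alkylated by the allylic bromide on the face away from the benzyl group, which should set C2' as R with high selectivity.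

Step 11
Reactants: 20 alkylated imide
Product: 21 methyl (2R)-2-(3-methylbut-2-en-1-yl)hex-5-ynoate
Conditions: NaOMe (cat.), MeOH/THF, 0 °C
Reagents that add atoms: methanol, CO
Why: Methanolysis of the exocyclic imide carbonyl (transesterification) releases the auxiliary under conditions mild enough to keep the α-centre.

Step 12
Reactants: 21 methyl ester
Product: 22 (3R)-2-methyl-3-(3-methylbut-2-en-1-yl)hept-6-yn-2-ol
Conditions: MeMgBr (4 equiv), CeCl3, THF, −78 → 0 °C
Reagents that add atoms: methylmagnesium bromide, C[Mg]Br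
Why: Double Grignard addition to the ester builds C1' with its two methyl groups and the hydroxyl that later leaves; CeCl3 suppresses enolisation so C2' should be kept.

Step 13
Reactants: 22 alkynyl carbinol
Product: 24 (2E,6R)-3,7-dimethyl-6-(3-methylbut-2-en-1-yl)oct-2-ene-1,7-diol, via alkenylalane 23 (not isolated)
Conditions: Me3Al (3 equiv), Cp2ZrCl2 (0.25 equiv), CH2Cl2, 0 °C → rt; then n-BuLi, THF, −78 °C; then (CH2O)n, −78 °C → rt
Reagents that add atoms: trimethylaluminium, C[Al](C)C; formaldehyde (as paraformaldehyde), C=O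
Why: Zr-catalysed syn-methylalumination (Negishi carboalumination) puts methyl on C5' and Al on C6' and so fixes C5'=C6' as E, and the lithium alanate is hydroxymethylated by formaldehyde with retention to add C7'.

Step 14
Reactants: 24 diol; 25 1-(triphenyl-λ5-phosphanylidene)propan-2-one
Product: 27 (3E,5E,9R)-10-hydroxy-6,10-dimethyl-9-(3-methylbut-2-en-1-yl)undeca-3,5-dien-2-one, via enal 26 (not isolated)
Conditions: MnO2, 25, CH2Cl2, rt → 40 °C
Reagents that add atoms: none
Why: Tandem oxidation–Wittig: MnO2 oxidises only the allylic alcohol and the stabilised ylide traps the enal to give the (E,E)-dienone of pseudoionone type (C7'=C8', C9' ketone).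

Step 15
Reactants: 27 dienone; 28 methyl methacrylate
Product: 29 methyl (2E,5R,8E,10E)-5-(2-hydroxypropan-2-yl)-2,8-dimethyl-12-oxotrideca-2,8,10-trienoate
Conditions: 28 (excess), second-generation Hoveyda–Grubbs catalyst RuCl2(H2IMes)(=CH-C6H4-2-OiPr) (5 mol %), CH2Cl2, 40 °C
Reagents that add atoms: none
Why: Olefin cross-metathesis exchanges the isopropylidene of the prenyl group for the methacrylate unit and should give the (E)-2-methyl enoate, while the internal conjugated dienone is unreactive; this brings C4'' to the ester level and deactivates the side-chain alkene toward acid before ring closure.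

Step 16
Reactants: 29 open-chain hydroxy dienone
Product: 30 methyl (2E)-2-methyl-4-{(1R,5R)-4,6,6-trimethyl-5-[(1E)-3-oxobut-1-en-1-yl]cyclohex-3-en-1-yl}but-2-enoate (ε-ring enone, 2'R,6'R, 2',6'-cis)
Conditions: ClSO3H (4 equiv), CH2Cl2, −78 °C; then aq. NaHCO3
Reagents that add atoms: none
Why: Cationic cyclisation of the pseudoionone-to-α-ionone type: the acid ionises the tertiary carbinol to the C1' cation, C6' of the (E)-dienone captures it through a chair-like transition state with the C2' side chain and the enone arm equatorial, so C6' should form cis to C2' (6'R, as in the kinetic cis-α-irone closure), and kinetic loss of a C4' proton gives the C4'=C5' ring alkene.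

Step 17
Reactants: 30 ring enone
Product: 31 vinyl carbinol (C9' tertiary alcohol, both epimers; ring and side chain as in 30)
Conditions: CH2=CHMgBr (1.2 equiv), THF, −40 → −10 °C
Reagents that add atoms: vinylmagnesium bromide, C=C[Mg]Br
Why: Grignard 1,2-addition to the ketone (ionone to vinylionol type) is faster than attack on the α-methyl enoate at low temperature; the new carbinol centre is erased in step 18.

Step 18
Reactants: 31 vinyl carbinol
Product: 32 C15 triphenylphosphonium bromide (7'E,9'E; ring 2'R,6'R; side-chain methyl ester)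
Conditions: PPh3·HBr, MeOH, rt
Reagents that add atoms: triphenylphosphine hydrobromide, [Br-].c1ccc(cc1)[PH+](c1ccccc1)c1ccccc1
Why: Allylic phosphonium salt formation with transposition: the acid ionises the carbinol to a pentadienyl cation and PPh3 adds at the terminal carbon C11', which should give mainly the (9'E) salt.

Step 19
Reactants: 32 phosphonium bromide; 33 (2E,4E,6E)-2,7-dimethylocta-2,4,6-trienedial
Product: 34 C25 polyenal (C12 aldehyde, all-E; ring 2'R,6'R; side-chain methyl ester)
Conditions: 33 (2 equiv), NaOMe, MeOH/CH2Cl2, 0 °C → rt; then heptane, 80 °C (Z to E)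
Reagents that add atoms: none
Why: Wittig olefination with an excess of the dialdehyde forms C11'=C12' on one side only, and warming should convert the Z isomer into the all-E polyene; the methyl ester is unaffected by methoxide.

Step 20
Reactants: 34 C25 polyenal
Product: 35 (11E)-11-iodo polyene (C11–C7' heptaene; ring 2'R,6'R; side-chain methyl ester)
Conditions: CrCl2 (6 equiv), CHI3 (2 equiv), THF/dioxane 1:6, 0 °C → rt, dark
Reagents that add atoms: iodoform, IC(I)I
Why: Takai olefination: the gem-dichromium species formed from iodoform and divalent chromium adds to the aldehyde and eliminates to the (E)-iodoalkene; the ester is inert.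

Step 21
Reactants: 14 trienyne carbinol; 35 polyenyl iodide
Product: 37 methyl ester of the target (C4''-oate; 2S,2'R,6'R, all-E), via alkenylalane 36 (not isolated)
Conditions: 14 (1.3 equiv), Me3Al (3.5 equiv), Cp2ZrCl2 (0.3 equiv), CH2Cl2, 0 °C → rt; volatiles removed; then THF, 35, Pd2(dba)3 (2.5 mol %), P(2-furyl)3 (10 mol %), ZnCl2 (30 mol %), rt, dark; Rochelle salt
Reagents that add atoms: trimethylaluminium, C[Al](C)C
Why: Cp2ZrCl2 and Me3Al generate a methylzirconocene cation that adds methyl and metal syn across the terminal alkyne C9≡C10 of 14 (methyl to C9, metal to C10, then Zr-to-Al exchange) to give alkenylalane 36; zerovalent palladium inserts into the C11–I bond of 35 with retention, the alkenyl group passes from Al through Zn to Pd, and reductive elimination forms C10–C11. The closest known reaction type is the one-pot Zr-catalysed methylalumination and Pd-catalysed alkenyl–alkenyl Negishi coupling used to build oligoenes from conjugated enynes and alkenyl halides. No ring is closed and no stereocentre is formed; the C9=C10 alkene is fixed as E by the syn addition (methyl cis to metal) and the C11=C12 alkene stays E through stereoretentive oxidative addition. The step needs regioselectivity (methyl on the internal carbon), which the terminal conjugated alkyne secures, and chemoselectivity, which holds because trisubstituted and conjugated alkenes are not carbometalated, the tertiary hydroxyl is masked as its dimethylaluminium alkoxide, and the ester of 35 meets the alane only in THF after excess Me3Al has been removed.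

Step 22
Reactants: 37 methyl ester of the target
Product: 38 target (CNP0409952.1)
Conditions: DIBAL-H (4 equiv), CH2Cl2, −78 °C, dark; Rochelle salt
Reagents that add atoms: none
Why: DIBAL-H reduction of the α,β-unsaturated ester in a 1,2 sense should give the (E)-allylic alcohol at C4'' and leave the polyene and the tertiary alcohol (present as its aluminate) unchanged.

**Compound list**

1 | (R)-lavandulol | CC(C)=CC[C@@H](CO)C(C)=C | starting material
2 | (R)-lavandulyl acetate | CC(C)=CC[C@@H](COC(C)=O)C(C)=C | intermediate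
3 | acetoxymercurio carbinol from 2 (carbinol epimers) | CC(C)=CC[C@@H](COC(C)=O)C(C)(O)C[Hg]OC(C)=O | intermediate (not isolated)
4 | (2S)-2-(2-hydroxypropan-2-yl)-5-methylhex-4-en-1-yl acetate | CC(C)=CC[C@@H](COC(C)=O)C(C)(C)O | intermediate (not isolated)
5 | (2S)-2-(2-hydroxypropan-2-yl)-5-methylhex-4-en-1-ol | CC(C)=CC[C@@H](CO)C(C)(C)O | intermediate
6 | bis(triethylsilyl) ether of 5 | CC(C)=CC[C@@H](CO[Si](CC)(CC)CC)C(C)(C)O[Si](CC)(CC)CC | intermediate
7 | (2R)-5-methyl-2-[2-(triethylsilyloxy)propan-2-yl]hex-4-enal | CC(C)=CC[C@@H](C=O)C(C)(C)O[Si](CC)(CC)CC | intermediate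
8 | triethyl (E)-3-methyl-4-phosphonobut-2-enoate | CCOC(=O)/C=C(\C)CP(=O)(OCC)OCC | starting material
9 | ethyl (2E,4E,6S)-3,9-dimethyl-6-[2-(triethylsilyloxy)propan-2-yl]deca-2,4,8-trienoate | CC(C)=CC[C@@H](/C=C/C(C)=C/C(=O)OCC)C(C)(C)O[Si](CC)(CC)CC | intermediate
10 | (2E,4E,6S)-3,9-dimethyl-6-[2-(triethylsilyloxy)propan-2-yl]deca-2,4,8-trien-1-ol | CC(C)=CC[C@@H](/C=C/C(C)=C/CO)C(C)(C)O[Si](CC)(CC)CC | intermediate
11 | (2E,4E,6S)-3,9-dimethyl-6-[2-(triethylsilyloxy)propan-2-yl]deca-2,4,8-trienal | CC(C)=CC[C@@H](/C=C/C(C)=C/C=O)C(C)(C)O[Si](CC)(CC)CC | intermediate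
12 | diethyl [3-(trimethylsilyl)prop-2-yn-1-yl]phosphonate | CCOP(=O)(CC#C[Si](C)(C)C)OCC | starting material
13 | C-trimethylsilyl, O-triethylsilyl derivative of 14 | CC(C)=CC[C@@H](/C=C/C(C)=C/C=C/C#C[Si](C)(C)C)C(C)(C)O[Si](CC)(CC)CC | intermediate (not isolated)
14 | (3S,4E,6E,8E)-2,6-dimethyl-3-(3-methylbut-2-en-1-yl)undeca-4,6,8-trien-10-yn-2-ol | CC(C)=CC[C@@H](/C=C/C(C)=C/C=C/C#C)C(C)(C)O | intermediate
15 | hex-5-ynoic acid | C#CCCCC(=O)O | starting material
16 | (S)-4-benzyloxazolidin-2-one | O=C1OC[C@H](Cc2ccccc2)N1 | starting material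
17 | hex-5-ynoic pivalic anhydride | C#CCCCC(=O)OC(=O)C(C)(C)C | intermediate (not isolated)
18 | (S)-4-benzyl-3-(hex-5-ynoyl)oxazolidin-2-one | O=C1OC[C@H](Cc2ccccc2)N1C(=O)CCCC#C | intermediate
19 | 1-bromo-3-methylbut-2-ene | CC(C)=CCBr | starting material
20 | (S)-4-benzyl-3-[(2R)-2-(3-methylbut-2-en-1-yl)hex-5-ynoyl]oxazolidin-2-one | O=C1OC[C@H](Cc2ccccc2)N1C(=O)[C@@H](CC=C(C)C)CCC#C | intermediate
21 | methyl (2R)-2-(3-methylbut-2-en-1-yl)hex-5-ynoate | COC(=O)[C@@H](CC=C(C)C)CCC#C | intermediate
22 | (3R)-2-methyl-3-(3-methylbut-2-en-1-yl)hept-6-yn-2-ol | C#CCC[C@H](CC=C(C)C)C(C)(C)O | intermediate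
23 | (E)-alkenyl(dimethyl)alane of 22 (O-dimethylaluminium alkoxide) | C[Al](C)/C=C(\C)CC[C@H](CC=C(C)C)C(C)(C)O[Al](C)C | intermediate (not isolated)
24 | (2E,6R)-3,7-dimethyl-6-(3-methylbut-2-en-1-yl)oct-2-ene-1,7-diol | OC/C=C(\C)CC[C@H](CC=C(C)C)C(C)(C)O | intermediate
25 | 1-(triphenyl-λ5-phosphanylidene)propan-2-one | CC(=O)C=P(c1ccccc1)(c1ccccc1)c1ccccc1 | starting material
26 | (2E,6R)-7-hydroxy-3,7-dimethyl-6-(3-methylbut-2-en-1-yl)oct-2-enal | O=C/C=C(\C)CC[C@H](CC=C(C)C)C(C)(C)O | intermediate (not isolated)
27 | (3E,5E,9R)-10-hydroxy-6,10-dimethyl-9-(3-methylbut-2-en-1-yl)undeca-3,5-dien-2-one | CC(=O)/C=C/C=C(\C)CC[C@H](CC=C(C)C)C(C)(C)O | intermediate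
28 | methyl methacrylate | C=C(C)C(=O)OC | starting material
29 | methyl (2E,5R,8E,10E)-5-(2-hydroxypropan-2-yl)-2,8-dimethyl-12-oxotrideca-2,8,10-trienoate | CC(=O)/C=C/C=C(\C)CC[C@H](C/C=C(\C)C(=O)OC)C(C)(C)O | intermediate
30 | methyl (2E)-2-methyl-4-{(1R,5R)-4,6,6-trimethyl-5-[(1E)-3-oxobut-1-en-1-yl]cyclohex-3-en-1-yl}but-2-enoate | CC(=O)/C=C/[C@@H]1C(C)=CC[C@H](C/C=C(\C)C(=O)OC)C1(C)C | intermediate
31 | vinyl carbinol from 30 (C9' epimers) | C=CC(C)(O)/C=C/[C@@H]1C(C)=CC[C@H](C/C=C(\C)C(=O)OC)C1(C)C | intermediate
32 | C15 triphenylphosphonium bromide (7'E,9'E; 2'R,6'R) | [Br-].c1ccc(cc1)[P+](c1ccccc1)(c1ccccc1)C/C=C(C)/C=C/[C@@H]1C(C)=CC[C@H](C/C=C(\C)C(=O)OC)C1(C)C | intermediate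
33 | (2E,4E,6E)-2,7-dimethylocta-2,4,6-trienedial | O=C/C(C)=C/C=C/C=C(\C)C=O | starting material
34 | C25 polyenal (C12 aldehyde, all-E; 2'R,6'R; C4'' methyl ester) | O=C/C(C)=C/C=C/C=C(C)/C=C/C=C(C)/C=C/[C@@H]1C(C)=CC[C@H](C/C=C(\C)C(=O)OC)C1(C)C | intermediate
35 | (11E)-11-iodo polyene (all-E; 2'R,6'R; C4'' methyl ester) | I/C=C/C(C)=C/C=C/C=C(C)/C=C/C=C(C)/C=C/[C@@H]1C(C)=CC[C@H](C/C=C(\C)C(=O)OC)C1(C)C | intermediate
36 | (E)-C10 alkenyl(dimethyl)alane of 14 (O-dimethylaluminium alkoxide) | CC(C)=CC[C@@H](/C=C/C(C)=C/C=C/C(C)=C/[Al](C)C)C(C)(C)O[Al](C)C | intermediate (not isolated)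
37 | methyl ester of the target (C4''-oate; 2S,2'R,6'R, all-E) | CC(C)=CC[C@@H](/C=C/C(C)=C/C=C/C(C)=C/C=C/C(C)=C/C=C/C=C(C)/C=C/C=C(C)/C=C/[C@@H]1C(C)=CC[C@H](C/C=C(\C)C(=O)OC)C1(C)C)C(C)(C)O | intermediate
38 | CNP0409952.1 (2S,2'R,6'R, all-E) | CC(C)=CC[C@@H](/C=C/C(C)=C/C=C/C(C)=C/C=C/C(C)=C/C=C/C=C(C)/C=C/C=C(C)/C=C/[C@@H]1C(C)=CC[C@H](C/C=C(\C)CO)C1(C)C)C(C)(C)O | target

**Count**

Total steps: 22. Longest linear sequence: 14 (steps 9–20, then 21 and 22).

**Steps most likely to fail**

Step 16 (ring closure). The open C1' cation may lose the C2' proton or take a hydride shift, which would erode the C2' configuration. Facial selectivity at C6' may be poor (2',6'-trans isomer), and the ring alkene may move into conjugation. Fallback: close the ring first at the C10 aldehyde stage as its N-phenyl imine and append the enone afterwards; it sets out from 24 and returns at 30. Cross-metathesis of 24 with 28 (same catalyst as step 15) should give the hydroxy enoate diol F1. MnO2 oxidation would give the enal F2. Condensation with aniline (MgSO4) would give the anil F3. Concentrated H2SO4 at −20 °C followed by aqueous hydrolysis (the classical citral-anil route to α-cyclocitral) would give the ring aldehyde F4, whose diastereomers can be separated at this small stage. Wittig reaction of F4 with 25 then gives 30.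

Step 21 (union). Carbometalation of the trienyne may be incomplete or non-regioselective, the alkenylalane may be protonated before coupling, and the polyenyl iodide may lose geometry or decompose during the coupling. Fallback: Suzuki–Miyaura coupling of two isolated partners; it sets out from 14 and 34 and returns at 37. Methylalumination of 14 as in step 21 followed by I2 (1 equiv, −78 °C) would give the (10E)-alkenyl iodide F5. Boryl olefination of 34 with Cl2CHBpin, CrCl2 and LiI would give the (E)-alkenyl pinacol boronate F6. Coupling of F5 with F6 using Pd(PPh3)4 and aqueous K3PO4 in THF gives 37.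

Step 15 (cross-metathesis). The conjugated dienone or the tertiary alcohol may sequester the catalyst, conversion may stall, or metathesis may occur at the dienone. Fallback: allylic oxidation in place of metathesis; it sets out from 27 and returns at 29. Catalytic SeO2 with t-BuOOH should oxidise the (E)-methyl of the prenyl group to the enal F7 (any allylic alcohol is taken on with MnO2). NaClO2/NaH2PO4/2-methylbut-2-ene would give the acid F8, and Me3SiCHN2 in MeOH gives 29.

**Further compounds**

F1 | step 16 | methyl (2E,5R,8E)-10-hydroxy-5-(2-hydroxypropan-2-yl)-2,8-dimethyldeca-2,8-dienoate | OC/C=C(\C)CC[C@H](C/C=C(\C)C(=O)OC)C(C)(C)O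
F2 | step 16 | methyl (2E,5R,8E)-5-(2-hydroxypropan-2-yl)-2,8-dimethyl-10-oxodeca-2,8-dienoate | O=C/C=C(\C)CC[C@H](C/C=C(\C)C(=O)OC)C(C)(C)O
F3 | step 16 | N-phenyl imine of F2 | c1ccccc1/N=C/C=C(\C)CC[C@H](C/C=C(\C)C(=O)OC)C(C)(C)O
F4 | step 16 | methyl (2E)-4-[(1R,5R)-5-formyl-4,6,6-trimethylcyclohex-3-en-1-yl]-2-methylbut-2-enoate | O=C[C@@H]1C(C)=CC[C@H](C/C=C(\C)C(=O)OC)C1(C)C
F5 | step 21 | (3S,4E,6E,8E,10E)-11-iodo-2,6,10-trimethyl-3-(3-methylbut-2-en-1-yl)undeca-4,6,8,10-tetraen-2-ol | CC(C)=CC[C@@H](/C=C/C(C)=C/C=C/C(C)=C/I)C(C)(C)O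
F6 | step 21 | (11E)-alkenyl pinacol boronate from 34 | CC1(C)OB(/C=C/C(C)=C/C=C/C=C(C)/C=C/C=C(C)/C=C/[C@@H]2C(C)=CC[C@H](C/C=C(\C)C(=O)OC)C2(C)C)OC1(C)C
F7 | step 15 | (2E,5R,8E,10E)-5-(2-hydroxypropan-2-yl)-2,8-dimethyl-12-oxotrideca-2,8,10-trienal | CC(=O)/C=C/C=C(\C)CC[C@H](C/C=C(\C)C=O)C(C)(C)O
F8 | step 15 | (2E,5R,8E,10E)-5-(2-hydroxypropan-2-yl)-2,8-dimethyl-12-oxotrideca-2,8,10-trienoic acid | CC(=O)/C=C/C=C(\C)CC[C@H](C/C=C(\C)C(=O)O)C(C)(C)O
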